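The ratio between the south-east and north rate constants comes first, for south-east has twice north's charge at the same temperature.

common to all: X 0.64 mol%
- north: E 0.19 M; L 2.5 equiv; J 9.5 mM; temperature 95 °C; run made earlier
- south: E 0.095 M; L 2.5 equiv; J 9.5 mM; temperature 106 °C; run made earlier
- south-east: E 0.38 M; L 2.5 equiv; J 9.5 mM; temperature 95 °C; run made earlier
- midnight: E 0.19 M (fed, over 2.5 d); L 2.50 equiv; J 9.50 mM; temperature 100 °C; all else is in the flask from the start; the feed brings no volume worth counting; time 4.0 d
- winter: E 0.19 M; L 2.50 equiv (fed, over 2.5 d); J 9.50 mM; temperature 100 °C; all else is in the flask from the start; the feed brings no volume worth counting; time 4.0 d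
- autumn: E 0.19 M (fed, over 2.5 d); L 2.50 equiv; J 9.50 mM; the addition at 80 °C, then warmed to 100 °C; the feed brings no volume worth counting; time 4.0 d
- spring: E 0.19 M (in portions, 3, over 2.5 d); L 2.50 equiv; J 9.50 mM; temperature 100 °C; first portion at the start, last at 2.5 d; time 4.0 d
- noon: E 0.19 M; L 2.50 equiv (fed, over 6.0 h); J 9.50 mM; temperature 100 °C; all else is in the flask from the start; the feed brings no volume worth counting; time 4.0 d

- north (time / d: G / %): 0.333: 0; 0.833: 9; 1.67: 19; 2.50: 28
- south (time / d: G / %): 0.833: 4; 1.67: 9; 2.50: 15; 3.00: 20
- south-east (time / d: G / %): 0.417: 16; 1.04: 41; 2.08: 69; 3.00: 78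

(scatter of a reading: 1.5 percentage points)

* which flask leads in amount of G, in percent of the E charged ("all alike" within 1.5 percentage points) (midnight / winter / autumn / spring / noon / all alike)
* how much G is there at the end, in percent of the E charged: midnight
* how much G is there at the end, in percent of the E charged: winter
* how much G is there at the end, in percent of the E charged: autumn
* how much G is there at the end, in percent of the E charged: spring
* how much G is there at the end, in percent of the E charged: noon



Take a molecule of E to have a steady chance per day of becoming G, a first-order constant k, read from the logarithm of the unconverted part; this is a working assumption, for the readings of south steepen with time. Between the middle readings north gives 0.140 d⁻¹ and south-east 0.619 d⁻¹, a ratio of 4.40, read with the scatter of 1.5 percentage points in it. [X] and [L] rose along with E, so the ratio is read as their effect on k.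

South, at half north's charge, gives 0.0730 d⁻¹. Multiplied by the same ratio, this puts 2.29 on north's k for the step from 95 °C to 106 °C. Spread evenly in the logarithm, that gives 0.205 d⁻¹ at 100 °C and 0.0454 d⁻¹ at 80 °C.

Now follow one molecule of E. In a flask fed with E, [X] and [L] are taken at their full values from the start, so a late molecule has the same k and less time, and the mean stay of a steady feed ends 1.25 d short of the full time. In autumn the mean molecule spends 1.25 d cold and 1.50 d warm, so it collects 0.364 of exposure, the rate constant summed over the mean stay. G is then estimated as the chance of conversion at that exposure, 30.5 %.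

Midnight, with k at 100 °C throughout, gives 43.0 %, and spring has the same mean stay. The weak link is [L], since the runs never moved it apart from [X]. If k follows [L], winter's exposure equals midnight's, and noon gives 54.8 %. If k ignores [L], winter and noon both reach 55.9 %. So noon stands above midnight, spring and autumn, and winter meets it in the second case.

The forecast, with slightly different figures, gave 42 % for midnight, 45 % for winter, 30 % for autumn, 42 % for spring and 52 % for noon: “Noon leads”.

The flasks give 42.0 % for midnight, 45.7 % for winter, 30.4 % for autumn, 41.2 % for spring and 55.3 % for noon, with noon in the lead.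

    E + X ⇌ X + Q (K = 2.50, k = 1.30 M⁻¹ min⁻¹, Ea = 66.0 kJ mol⁻¹, ΔH = −22.0 kJ mol⁻¹)
    L + J → D (k = 0.250 M⁻¹ min⁻¹, Ea = 95.0 kJ mol⁻¹)
    L + X + Q → X + G (k = 0.450 M⁻² min⁻¹, Ea = 80.0 kJ mol⁻¹)
    (constants at 100 °C)

In autumn, Q's half-life through the step with L is 8.2 d at 2.22 d, far longer than the relaxation half-life of 0.217 d for E and Q by the first step alone at 4.00 d, and at 2.22 d Q falls back 2.2 times faster than it goes on. The step with L is first order in [L], and autumn's exposure of 0.364, which gives 30.5 % against 30.4 %, scaled by 1.68 for the neighbour of autumn with 4.20 equiv of L gives 45.7 %, and that neighbour holds 45.2 %.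

The earlier runs and the new flask are simulated for an exercise; the scatter is artificial.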